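**Analysis of the target**

Hansforester A is an open-chain tetraester of five units joined head to tail. These are a 2,4-dihydroxy-6-methylbenzoyl cap (ring A), an (R)-3-hydroxybutanoate link (fragment B), a 2,4-dihydroxy-6-[(R)-2-hydroxypropyl]benzoate (ring C), a second (R)-3-hydroxybutanoate (fragment D) and a terminal 5-[(R)-2-hydroxypropyl]resorcinol (ring E); the three benzene rings are the only rings. All four stereocentres are O-acylated methyl carbinols of (R) configuration; esters and arenes insulate them from each other, so none can direct another and each must be set on its own. The sensitive features are the two β-acyloxy esters (prone to base-induced β-elimination), the six free phenols, and the ring C seco-acid, which closes to a six-membered lactone whenever its side-chain hydroxyl is free beside an activated or esterified carboxyl. Two of the four esters are benzoates flanked by two ortho substituents, which resist attack at the carbonyl carbon. The difficulty is therefore one of order: like groups must be told apart, and the hindered esters made without lactonisation or elimination. The route rests on one feature of ring C: the carboxyl carbon sits on C1 and the three-carbon chain on the neighbouring C6, with phenol oxygens on C2 and C4. This is the pattern left when an aryne with an oxygen beside its triple bond takes up a carbon nucleophile and CO2 across that bond; ring E is the same unit without the C1 carboxyl.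

**Retrosynthetic reasoning**

Global deprotection. Target 30 is traced to its hexabenzyl ether 29. None of the four esters is benzylic, so hydrogenolysis under neutral conditions frees all six phenols in the last step and the free resorcinols never have to survive a coupling.

Ester between fragment B and ring C. In 29 the ester between the fragment B carboxyl and the ring C carbinol is cut, giving acid 24 (rings A and B) and alcohol 28 (rings C, D, E). It is an unhindered aliphatic ester and the cut is the most convergent one available. The forward reaction must acylate a secondary alcohol with a β-aroyloxy acid without β-elimination, and before the hydroxyl of 28 turns on its neighbouring benzoate.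

Ester between fragment D and ring E. Alcohol 28 comes from silyl ether 27, which is cut in the same way into acid 26 and alcohol 17. The silyl group keeps the ring C side-chain oxygen silent until the D–E ester is in place.

The two hindered aryl esters. Acids 24 and 26 come from allyl esters 23 and 25. In each, the O–alkyl bond of the benzoate is cut rather than the acyl–O bond, giving benzoic acids 22 and 15 and the single hydroxy ester 19. The forward reaction is then an SN2 displacement at the carbinol by the carboxylate under Mitsunobu conditions, with inversion from (S) to (R). The shielded carbonyl is never attacked, and acid 15 is never turned into an acyl electrophile that its own side-chain oxygen could reach. The allyl ester is later freed under neutral palladium catalysis.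

Simple building blocks. Hydroxy ester 19 comes from methyl ester 18 by transesterification. Acid 22 comes from orsellinic acid 20 through its perbenzylated ester 21.

Ring E from the ring C unit. Alcohol 17 is traced through silyl ether 16 to acid 15 by removing the aryl–carboxyl bond; the forward reaction is a protodecarboxylation. One intermediate then serves as the ring C acid and as the source of ring E, and one asymmetric reduction supplies two of the four stereocentres.

Carbinol and seco-acid. Acid 15 is the silyl-trapped open form of lactone 12. Lactone 12 comes from keto acid 10 by enzymatic reduction of a methyl ketone, and 10 from isocoumarin 9 by hydrolysis, since the enol lactone of 9 is a masked methyl ketone and carboxylic acid.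

Key disconnection. In isocoumarin 9 the two aryl–carbon bonds at C4a and C8a and the O–C3 bond are cut, leading to aryne 8, propyne 6 and carbon dioxide 7. Aryne 8 is released from silyl triflate 5. All carbons of the ring C unit then arrive in one operation, and the benzyloxy group beside the aryne bond fixes which carbon takes the alkyne and which takes CO2.

Aryne precursor. Silyl triflate 5 comes from bromophenol 2 by O-silylation, bromine–lithium exchange with O-to-C silyl shift, and triflation; 2 comes from phenol 1 by ortho-bromination.

**Alternatives that were turned down**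

Alternative 1: Ring A is built last. The C1–C6 bond of its benzene ring and the ester C–O bond to fragment B are cut, which leads back to the dioxinone A2 and the alcohol A3 that carries rings C and E and both hydroxybutanoate links.
- Forward key step: on heating, A2 fragments by retro-[4+2] and the reactive acyl species acylates the fragment B hydroxyl of A3. Mild base and then acid close the resulting open chain by aldol condensation and dehydration to the free resorcylate A1.
- For: the hindered A–B ester is formed under neutral heat before the ring exists, with retention at the carbinol, and ring A needs no protection. On that single bond it is at least as good as the Mitsunobu esterification of acid 22.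
- Against: it constructs the one ring that can be bought as its acid (20). A2 needs several steps of its own. The aromatisation has to run at the last stage on a derivative of A3 that holds two β-acyloxy esters and the hindered ring C benzoate, and the base that drives the aldol is the base that triggers β-elimination. Polycarbonyl chains of this kind can also close through oxygen to pyranones.
- Comparison: it leaves rings C and E and their stereocentres unsolved. The chosen strategy spends its complexity-building step early, on simple material, and on the two units for which no correctly substituted precursor can be bought.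

Alternative 2: Ring C is built last by cycloaddition. Two C–C bonds of ring C are cut, leading to the linear alkynoate A5, which already carries all four stereocentres and three esters, and the bis-silyloxy diene A6.
- Forward key step: thermal [4+2] addition, then loss of the methoxy group and desilylation, aromatises the adduct to A4. The polarisation of A6 places one hydroxyl ortho and one para to the ester.
- For: it is convergent. The hindered C–D ester is made as an unhindered alkynoate ester, and the ring C carbinol is acylated before ring C exists, so the lactonisation problem disappears. On both points it is stronger than the chosen route.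
- Against: β-alkyl alkynoates are sluggish dienophiles and need long heating with excess diene. A5 has a propargylic methylene beside an acyloxy carbinol, open to propargyl–allenyl isomerisation and to elimination. A failure costs the whole chain. Ring E still needs its own synthesis.
- Comparison: the chosen strategy accepts two Mitsunobu esterifications and one silyl group. In return its key step runs at the start of the route and one monomer serves both rings C and E.

Alternative 3: The hydroxybutanoate link is assembled from an epoxide. The CH2–carbonyl bond and the ester C–O bond of fragment D are cut.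
- Forward key step: (R)-propylene oxide A8, carbon monoxide A9 and alcohol 17 combine under catalysis by dicobalt octacarbonyl A10 in the presence of 3-hydroxypyridine A11 to give the D–E alcohol A7. The cobaltate opens the epoxide at CH2, CO inserts and the alcohol cleaves the acylcobalt; the stereocentre is retained.
- For: it is atom-economic and protecting-group-free and starts from the cheapest chiral source. For making the link it is more direct than the allyl ester, Mitsunobu and deallylation sequence used here.
- Against: the known reaction uses the alcohol as solvent. With a secondary alcohol as limiting partner, the acylcobalt can be taken by the product's own hydroxyl or can close to a four-membered lactone, which leads to oligomers. A7 carries an (R)-hydroxyl, so the ring C acid would have to be joined with retention, by attack of a β-hydroxy ester on an activated form of acid 15. That is the mode that invites lactonisation.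
- Comparison: it addresses the simplest bonds of the molecule and leaves both arene units to be made by other means. The chosen strategy makes those units and their carbinols from one intermediate.

Key step: step 3

Remark on the chemistry (assumption): phenol 1 is taken as a purchasable compound, because statistical dibenzylation of phloroglucinol is not a dependable step. The (R)-selective ketoreductase is chosen from a commercial enzyme panel. IPr = 1,3-bis(2,6-diisopropylphenyl)imidazol-2-ylidene; TBS = tert-butyldimethylsilyl.

**Route**

Step 1
Reactants: 1 3,5-bis(benzyloxy)phenol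
Product: 2 2-bromo-3,5-bis(benzyloxy)phenol
Conditions: NBS (1.0 equiv), CH2Cl2, –78 °C to 0 °C
Reagents that add atoms: N-bromosuccinimide, O=C1CCC(=O)N1Br
Why: Electrophilic aromatic bromination. C2 and C6 are equivalent and ortho to the free hydroxyl; in a non-polar solvent at low temperature they should be preferred over C4, which is flanked by two benzyloxy groups, because the phenol hydrogen-bonds the reagent.

Step 2
Reactants: 2 2-bromo-3,5-bis(benzyloxy)phenol
Product: 5 3,5-bis(benzyloxy)-2-(trimethylsilyl)phenyl trifluoromethanesulfonate, via aryl trimethylsilyl ether 3 (not isolated), via lithium 2-silylphenoxide 4 (not isolated)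
Conditions: HMDS, THF, 70 °C, then evaporation; n-BuLi, THF, –78 °C; Tf2O, –78 °C to rt
Reagents that add atoms: hexamethyldisilazane, C[Si](C)(C)N[Si](C)(C)C; trifluoromethanesulfonic anhydride, O=S(=O)(OS(=O)(=O)C(F)(F)F)C(F)(F)F
Why: O-Silylation, then bromine–lithium exchange, which at –78 °C is faster than deprotonation of the benzyl ethers. The aryllithium takes the silyl group from oxygen (anionic 1,3 O-to-C shift, retro-Brook rearrangement) and the resulting phenoxide is triflated; this is the standard entry to ortho-silylaryl triflates.

Step 3
Reactants: 5 3,5-bis(benzyloxy)-2-(trimethylsilyl)phenyl trifluoromethanesulfonate; 6 propyne; 7 carbon dioxide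
Product: 9 6,8-bis(benzyloxy)-3-methylisocoumarin, via 3,5-bis(benzyloxy)benzyne 8 (not isolated)
Conditions: (IPr)CuCl (10 mol %), CsF (3 equiv), Cs2CO3 (0.5 equiv), propyne (2 equiv, THF solution), CO2 (1 atm), MeCN, 80 °C, sealed vessel
Reagents that add atoms: none
Why: Fluoride attacks silicon in 5 and expels triflate to give aryne 8, while the base and (IPr)CuCl convert propyne into the monovalent copper propynide. The benzyloxy group on C3 of 8 polarises the strained triple bond by induction, so the propynyl group goes to the distal carbon C1 and copper ends on C2, next to the benzyloxy group; these two carbons become C4a and C8a of 9. The arylcopper, made nucleophilic by the carbene ligand, should insert CO2 faster than it is protonated in the aprotic medium, giving the copper 2-alkynylbenzoate. The carboxylate oxygen then adds to the copper-activated alkyne at its methyl-bearing carbon, a 6-endo-dig O–C closure that forms the pyranone ring, and protonolysis of the vinylcopper by propyne or hydrogen carbonate releases 9 and returns the acetylide. The closest known reaction type is the copper–carbene-catalysed three-component coupling of arynes, terminal alkynes and CO2 to isocoumarins, applied here to the smallest alkyne and a dialkoxy aryne. No stereocentre is formed. Two selectivities are needed: the regiochemistry of addition to the aryne, secured by the C3 benzyloxy group (the C5 group is remote and does not oppose it), and 6-endo over 5-exo closure, secured by the bulky carbene ligand on copper and the alkyl terminus of the alkyne. Slow release of 8 by sparingly soluble CsF should keep the aryne from outrunning the catalytic cycle.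

Step 4
Reactants: 9 6,8-bis(benzyloxy)-3-methylisocoumarin
Product: 10 2,4-bis(benzyloxy)-6-(2-oxopropyl)benzoic acid
Conditions: KOH, EtOH/H2O, 80 °C; then 1 M HCl to pH 3, 0 °C
Reagents that add atoms: water (as KOH/H2O), O
Why: Saponification of the enol lactone. Hydroxide adds to C1 and the ring opens to the carboxylate and an enolate that is protonated to the methyl ketone, as is usual for 3-alkylisocoumarins; benzyl ethers are inert to base.

Step 5
Reactants: 10 2,4-bis(benzyloxy)-6-(2-oxopropyl)benzoic acid
Product: 12 (R)-6,8-bis(benzyloxy)-3-methyl-3,4-dihydroisocoumarin, via (R)-hydroxy acid 11 (not isolated)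
Conditions: (R)-selective ketoreductase (Lactobacillus kefir alcohol dehydrogenase type), NADP+ (cat.), MgSO4 (1 mM), i-PrOH (10 vol %), DMSO (5 vol %), phosphate buffer pH 7, 30 °C; then 1 M HCl to pH 2, EtOAc, rt
Reagents that add atoms: none
Why: Enzymatic carbonyl reduction with cofactor recycling by isopropanol. The two flanks of the ketone differ sharply in size (methyl against arylmethyl), so an enzyme of this class should deliver hydride to the Si face and give the (R)-carbinol; δ-keto acids are known substrates of ketoreductases. Acidification closes the six-membered lactone by attack of the carbinol oxygen on the carboxyl, which makes the product neutral, extractable and configurationally secure.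

Step 6
Reactants: 12 (R)-6,8-bis(benzyloxy)-3-methyl-3,4-dihydroisocoumarin
Product: 15 (R)-2,4-bis(benzyloxy)-6-[2-(tert-butyldimethylsilyloxy)propyl]benzoic acid, via potassium hydroxy carboxylate 13 (not isolated), via silyl ether silyl ester 14 (not isolated)
Conditions: KOH (1.1 equiv), THF/MeOH/H2O, 60 °C, evaporation (toluene azeotrope); TBSCl (3 equiv), imidazole (6 equiv), DMF, rt; K2CO3, MeOH/THF/H2O, rt, then dilute HCl to pH 4, 0 °C
Reagents that add atoms: water (as KOH/H2O), O; tert-butyldimethylsilyl chloride, CC(C)(C)[Si](C)(C)Cl
Why: Lactone saponification, exhaustive silylation and selective solvolysis of the much more labile silyl ester, the standard way to trap a seco-acid as its O-silyl ether. No bond to the stereocentre is broken.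

Step 7
Reactants: 15 (R)-2,4-bis(benzyloxy)-6-[2-(tert-butyldimethylsilyloxy)propyl]benzoic acid
Product: 16 (R)-{[1-(3,5-bis(benzyloxy)phenyl)propan-2-yl]oxy}(tert-butyl)dimethylsilane
Conditions: Ag2CO3 (10 mol %), AcOH (5 mol %), DMSO, 120 °C
Reagents that add atoms: none
Why: Silver-catalysed protodecarboxylation of an ortho,ortho′-disubstituted benzoic acid. The two ortho groups twist the silver carboxylate out of the ring plane and ease loss of CO2, the ipso carbon is further activated by the ortho and para benzyloxy groups, and the arylsilver is protonated. The silyl ether prevents the lactonisation that a free hydroxyl would undergo.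

Step 8
Reactants: 16 (R)-{[1-(3,5-bis(benzyloxy)phenyl)propan-2-yl]oxy}(tert-butyl)dimethylsilane
Product: 17 (R)-1-[3,5-bis(benzyloxy)phenyl]propan-2-ol
Conditions: TBAF, THF, rt
Reagents that add atoms: none
Why: Fluoride cleavage of a secondary silyl ether; with no ester in the molecule the basicity of the reagent is harmless.

Step 9
Reactants: 18 methyl (S)-3-hydroxybutanoate
Product: 19 allyl (S)-3-hydroxybutanoate
Conditions: allyl alcohol (solvent), Ti(OiPr)4 (10 mol %), 95 °C, MeOH distilled off
Reagents that add atoms: allyl alcohol, C=CCO
Why: Titanate-catalysed transesterification under neutral conditions, which β-hydroxy esters tolerate without dehydration; the stereocentre is not involved.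

Step 10
Reactants: 20 orsellinic acid
Product: 21 benzyl 2,4-bis(benzyloxy)-6-methylbenzoate
Conditions: BnBr (3.5 equiv), K2CO3 (4 equiv), DMF, rt to 60 °C
Reagents that add atoms: benzyl bromide, BrCc1ccccc1
Why: Alkylation of the carboxylate and then of both phenoxides (Williamson ether synthesis). Esterification comes first and removes the risk of decarboxylation; the hydrogen-bonded ortho phenol needs the gentle warming.

Step 11
Reactants: 21 benzyl 2,4-bis(benzyloxy)-6-methylbenzoate
Product: 22 2,4-bis(benzyloxy)-6-methylbenzoic acid
Conditions: KOH (excess), dioxane/MeOH/H2O, 100 °C; then 1 M HCl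
Reagents that add atoms: water (as KOH/H2O), O
Why: Saponification of a hindered benzoate, slow but clean under forcing conditions because the aryl benzyl ethers are stable to hydroxide.

Step 12
Reactants: 22 2,4-bis(benzyloxy)-6-methylbenzoic acid; 19 allyl (S)-3-hydroxybutanoate
Product: 23 allyl (R)-3-{[2,4-bis(benzyloxy)-6-methylbenzoyl]oxy}butanoate
Conditions: PPh3, DIAD, toluene, 0 °C to rt
Reagents that add atoms: none
Why: Mitsunobu esterification. The carbinol of 19 is activated as its alkoxyphosphonium ion and displaced by the carboxylate in an SN2 step, so (S) becomes (R), and the shielded carbonyl of 22 is never attacked. Ortho-disubstituted benzoic acids are acidic enough to be good partners.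

Step 13
Reactants: 23 allyl (R)-3-{[2,4-bis(benzyloxy)-6-methylbenzoyl]oxy}butanoate
Product: 24 (R)-3-{[2,4-bis(benzyloxy)-6-methylbenzoyl]oxy}butanoic acid
Conditions: Pd(PPh3)4 (5 mol %), morpholine, THF, rt
Reagents that add atoms: none
Why: Tsuji–Trost deallylation. Zerovalent palladium ionises the allyl ester to a π-allyl complex and the carboxylate, and morpholine takes the allyl group; the medium stays near neutral, so the β-aroyloxy ester should not eliminate.

Step 14
Reactants: 15 (R)-2,4-bis(benzyloxy)-6-[2-(tert-butyldimethylsilyloxy)propyl]benzoic acid; 19 allyl (S)-3-hydroxybutanoate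
Product: 25 allyl (R)-3-({2,4-bis(benzyloxy)-6-[(R)-2-(tert-butyldimethylsilyloxy)propyl]benzoyl}oxy)butanoate
Conditions: PPh3, DIAD, toluene, 0 °C to rt
Reagents that add atoms: none
Why: Mitsunobu esterification with inversion at the carbinol of 19, (S) to (R). Acid 15 acts only as a carboxylate nucleophile, so no acyl electrophile is formed that its silyloxy side chain could capture as the lactone.

Step 15
Reactants: 25 allyl (R)-3-({2,4-bis(benzyloxy)-6-[(R)-2-(tert-butyldimethylsilyloxy)propyl]benzoyl}oxy)butanoate
Product: 26 (R)-3-({2,4-bis(benzyloxy)-6-[(R)-2-(tert-butyldimethylsilyloxy)propyl]benzoyl}oxy)butanoic acid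
Conditions: Pd(PPh3)4 (5 mol %), morpholine, THF, rt
Reagents that add atoms: none
Why: Tsuji–Trost deallylation as in step 13; silyl ether, benzyl ethers and the aryl ester are untouched.

Step 16
Reactants: 26 (R)-3-({2,4-bis(benzyloxy)-6-[(R)-2-(tert-butyldimethylsilyloxy)propyl]benzoyl}oxy)butanoic acid; 17 (R)-1-[3,5-bis(benzyloxy)phenyl]propan-2-ol
Product: 27 (R)-1-[3,5-bis(benzyloxy)phenyl]propan-2-yl (R)-3-({2,4-bis(benzyloxy)-6-[(R)-2-(tert-butyldimethylsilyloxy)propyl]benzoyl}oxy)butanoate
Conditions: DCC (1.3 equiv), DMAP (10 mol %), CH2Cl2, –10 °C to rt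
Reagents that add atoms: none
Why: Steglich esterification of an unhindered aliphatic acid with a secondary alcohol through the O-acylisourea and the acylpyridinium ion. Low temperature and only catalytic DMAP should keep acyl transfer ahead of α-deprotonation and loss of the β-aroyloxy group; neither carbinol is touched.

Step 17
Reactants: 27 (R)-1-[3,5-bis(benzyloxy)phenyl]propan-2-yl (R)-3-({2,4-bis(benzyloxy)-6-[(R)-2-(tert-butyldimethylsilyloxy)propyl]benzoyl}oxy)butanoate
Product: 28 (R)-1-[3,5-bis(benzyloxy)phenyl]propan-2-yl (R)-3-({2,4-bis(benzyloxy)-6-[(R)-2-hydroxypropyl]benzoyl}oxy)butanoate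
Conditions: HF·pyridine, THF/pyridine, 0 °C to rt
Reagents that add atoms: none
Why: Buffered acidic fluoride desilylation. No alkoxide is formed, so the freed hydroxyl should neither attack the neighbouring hindered benzoate (relactonisation) nor set off β-elimination; the alcohol is taken on without storage.

Step 18
Reactants: 28 (R)-1-[3,5-bis(benzyloxy)phenyl]propan-2-yl (R)-3-({2,4-bis(benzyloxy)-6-[(R)-2-hydroxypropyl]benzoyl}oxy)butanoate; 24 (R)-3-{[2,4-bis(benzyloxy)-6-methylbenzoyl]oxy}butanoic acid
Product: 29 hexa-O-benzylhansforester A
Conditions: DCC (1.3 equiv), DMAP (10 mol %), CH2Cl2, –10 °C to rt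
Reagents that add atoms: none
Why: Steglich esterification as in step 16. Intermolecular acylation of the secondary hydroxyl by the acylpyridinium ion should be faster than its intramolecular attack on the doubly ortho-substituted benzoate.

Step 19
Reactants: 29 hexa-O-benzylhansforester A
Product: 30 hansforester A
Conditions: H2 (1 atm), Pd/C (10 %), EtOAc/MeOH, rt
Reagents that add atoms: none
Why: Hydrogenolysis of six aryl benzyl ethers over palladium on carbon under neutral conditions. None of the four esters is benzylic, and no aliphatic hydroxyl is left free to migrate or lactonise.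

**Compound list**

1 | 3,5-bis(benzyloxy)phenol | Oc1cc(OCc2ccccc2)cc(OCc2ccccc2)c1 | starting material
2 | 2-bromo-3,5-bis(benzyloxy)phenol | Oc1cc(OCc2ccccc2)cc(OCc2ccccc2)c1Br | intermediate
3 | [2-bromo-3,5-bis(benzyloxy)phenoxy]trimethylsilane | C[Si](C)(C)Oc1cc(OCc2ccccc2)cc(OCc2ccccc2)c1Br | intermediate
4 | lithium 3,5-bis(benzyloxy)-2-(trimethylsilyl)phenoxide | [Li+].[O-]c1cc(OCc2ccccc2)cc(OCc2ccccc2)c1[Si](C)(C)C | intermediate
5 | 3,5-bis(benzyloxy)-2-(trimethylsilyl)phenyl trifluoromethanesulfonate | C[Si](C)(C)c1c(OS(=O)(=O)C(F)(F)F)cc(OCc2ccccc2)cc1OCc1ccccc1 | intermediate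
6 | propyne | CC#C | starting material
7 | carbon dioxide | O=C=O | starting material
8 | 3,5-bis(benzyloxy)benzyne | C1#CC(OCc2ccccc2)=CC(OCc2ccccc2)=C1 | intermediate
9 | 6,8-bis(benzyloxy)-3-methylisocoumarin | CC1=Cc2cc(OCc3ccccc3)cc(OCc3ccccc3)c2C(=O)O1 | intermediate
10 | 2,4-bis(benzyloxy)-6-(2-oxopropyl)benzoic acid | CC(=O)Cc1cc(OCc2ccccc2)cc(OCc2ccccc2)c1C(=O)O | intermediate
11 | (R)-2,4-bis(benzyloxy)-6-(2-hydroxypropyl)benzoic acid | O[C@H](C)Cc1cc(OCc2ccccc2)cc(OCc2ccccc2)c1C(=O)O | intermediate
12 | (R)-6,8-bis(benzyloxy)-3-methyl-3,4-dihydroisocoumarin | O=C1O[C@H](C)Cc2cc(OCc3ccccc3)cc(OCc3ccccc3)c12 | intermediate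
13 | potassium (R)-2,4-bis(benzyloxy)-6-(2-hydroxypropyl)benzoate | O[C@H](C)Cc1cc(OCc2ccccc2)cc(OCc2ccccc2)c1C(=O)[O-].[K+] | intermediate
14 | tert-butyldimethylsilyl (R)-2,4-bis(benzyloxy)-6-[2-(tert-butyldimethylsilyloxy)propyl]benzoate | CC(C)(C)[Si](C)(C)O[C@H](C)Cc1cc(OCc2ccccc2)cc(OCc2ccccc2)c1C(=O)O[Si](C)(C)C(C)(C)C | intermediate
15 | (R)-2,4-bis(benzyloxy)-6-[2-(tert-butyldimethylsilyloxy)propyl]benzoic acid | CC(C)(C)[Si](C)(C)O[C@H](C)Cc1cc(OCc2ccccc2)cc(OCc2ccccc2)c1C(=O)O | intermediate
16 | (R)-{[1-(3,5-bis(benzyloxy)phenyl)propan-2-yl]oxy}(tert-butyl)dimethylsilane | CC(C)(C)[Si](C)(C)O[C@H](C)Cc1cc(OCc2ccccc2)cc(OCc2ccccc2)c1 | intermediate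
17 | (R)-1-[3,5-bis(benzyloxy)phenyl]propan-2-ol | O[C@H](C)Cc1cc(OCc2ccccc2)cc(OCc2ccccc2)c1 | intermediate
18 | methyl (S)-3-hydroxybutanoate | O[C@@H](C)CC(=O)OC | starting material
19 | allyl (S)-3-hydroxybutanoate | O[C@@H](C)CC(=O)OCC=C | intermediate
20 | orsellinic acid (2,4-dihydroxy-6-methylbenzoic acid) | Cc1cc(O)cc(O)c1C(=O)O | starting material
21 | benzyl 2,4-bis(benzyloxy)-6-methylbenzoate | Cc1cc(OCc2ccccc2)cc(OCc2ccccc2)c1C(=O)OCc1ccccc1 | intermediate
22 | 2,4-bis(benzyloxy)-6-methylbenzoic acid | Cc1cc(OCc2ccccc2)cc(OCc2ccccc2)c1C(=O)O | intermediate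
23 | allyl (R)-3-{[2,4-bis(benzyloxy)-6-methylbenzoyl]oxy}butanoate | Cc1cc(OCc2ccccc2)cc(OCc2ccccc2)c1C(=O)O[C@H](C)CC(=O)OCC=C | intermediate
24 | (R)-3-{[2,4-bis(benzyloxy)-6-methylbenzoyl]oxy}butanoic acid | Cc1cc(OCc2ccccc2)cc(OCc2ccccc2)c1C(=O)O[C@H](C)CC(=O)O | intermediate
25 | allyl (R)-3-({2,4-bis(benzyloxy)-6-[(R)-2-(tert-butyldimethylsilyloxy)propyl]benzoyl}oxy)butanoate | CC(C)(C)[Si](C)(C)O[C@H](C)Cc1cc(OCc2ccccc2)cc(OCc2ccccc2)c1C(=O)O[C@H](C)CC(=O)OCC=C | intermediate
26 | (R)-3-({2,4-bis(benzyloxy)-6-[(R)-2-(tert-butyldimethylsilyloxy)propyl]benzoyl}oxy)butanoic acid | CC(C)(C)[Si](C)(C)O[C@H](C)Cc1cc(OCc2ccccc2)cc(OCc2ccccc2)c1C(=O)O[C@H](C)CC(=O)O | intermediate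
27 | (R)-1-[3,5-bis(benzyloxy)phenyl]propan-2-yl (R)-3-({2,4-bis(benzyloxy)-6-[(R)-2-(tert-butyldimethylsilyloxy)propyl]benzoyl}oxy)butanoate | CC(C)(C)[Si](C)(C)O[C@H](C)Cc1cc(OCc2ccccc2)cc(OCc2ccccc2)c1C(=O)O[C@H](C)CC(=O)O[C@H](C)Cc1cc(OCc2ccccc2)cc(OCc2ccccc2)c1 | intermediate
28 | (R)-1-[3,5-bis(benzyloxy)phenyl]propan-2-yl (R)-3-({2,4-bis(benzyloxy)-6-[(R)-2-hydroxypropyl]benzoyl}oxy)butanoate | O[C@H](C)Cc1cc(OCc2ccccc2)cc(OCc2ccccc2)c1C(=O)O[C@H](C)CC(=O)O[C@H](C)Cc1cc(OCc2ccccc2)cc(OCc2ccccc2)c1 | intermediate
29 | hexa-O-benzylhansforester A (all six phenols as benzyl ethers) | Cc1cc(OCc2ccccc2)cc(OCc2ccccc2)c1C(=O)O[C@H](C)CC(=O)O[C@H](C)Cc1cc(OCc2ccccc2)cc(OCc2ccccc2)c1C(=O)O[C@H](C)CC(=O)O[C@H](C)Cc1cc(OCc2ccccc2)cc(OCc2ccccc2)c1 | intermediate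
30 | hansforester A | Cc1cc(O)cc(O)c1C(=O)O[C@H](C)CC(=O)O[C@H](C)Cc1cc(O)cc(O)c1C(=O)O[C@H](C)CC(=O)O[C@H](C)Cc1cc(O)cc(O)c1 | target

**Step count and risk**

Total: 19 steps. Longest linear sequence: 12 steps (steps 1–6, then 14–19; the branch through steps 7 and 8 is equally long).

Least certain steps:

Step 3 (key step). The most likely failure is protonation of the arylcopper intermediate by propyne before CO2 is captured, which would end in simple alkynylation of the arene. Closure in the 5-exo sense and consumption of the aryne by carboxylate oxygen are further losses, and the volatility of propyne makes the acetylide concentration hard to hold. Fallback: benzyl ester 21 is deprotonated at its ring methyl group with LDA at –78 °C (lateral lithiation) and acylated with N-methoxy-N-methylacetamide to give benzyl 2,4-bis(benzyloxy)-6-(2-oxopropyl)benzoate F1. Saponification of F1 with KOH returns to the route at keto acid 10.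

Step 1. Bromination at C4, para to the hydroxyl, or double bromination may compete, since all three free ring positions are activated by three oxygens. Fallback: phenol 1 is converted with isopropyl isocyanate into 3,5-bis(benzyloxy)phenyl isopropylcarbamate F2. Carbamate-directed ortho-lithiation (n-BuLi, TMEDA, –78 °C, after N-silylation in the flask) and quenching with chlorotrimethylsilane give 3,5-bis(benzyloxy)-2-(trimethylsilyl)phenyl isopropylcarbamate F3; the only positions ortho to the carbamate are the equivalent C2 and C6. Cleavage with diethylamine and DBU and triflation of the phenoxide with N-phenyltriflimide return to the route at silyl triflate 5.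

Step 5. The enzyme may bind the bulky, anionic substrate poorly, so that conversion stalls or facial selectivity is low. Fallback: isocoumarin 9 is hydrogenated at its C3=C4 enol-lactone double bond with a chiral ruthenium carbene–diamine catalyst (assembled from [Ru(cod)(2-methylallyl)2], a chiral azolium salt, a chiral 1,2-diamine and NaOt-Bu; H2 under pressure), a reaction type known for 3-substituted isocoumarins. The catalyst enantiomer that gives the (R)-lactone is chosen, and the route is rejoined at lactone 12 without passing through 10; benzyl ethers survive homogeneous hydrogenation.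

Step 7. At 120 °C the silyl ether may be lost, after which lactonisation would overtake loss of CO2; extrusion may also be slow for so electron-rich an acid. Fallback: ring E is made without a carboxyl group ever being attached, at the cost of the shared monomer. Phenol 1 is converted with p-toluenesulfonyl chloride and triethylamine into 3,5-bis(benzyloxy)phenyl 4-methylbenzenesulfonate F4. Palladium-catalysed mono-α-arylation of acetone ([Pd(cinnamyl)Cl]2, di(1-adamantyl)(2-morpholinophenyl)phosphine, Cs2CO3, acetone, 90 °C) gives 1-[3,5-bis(benzyloxy)phenyl]propan-2-one F5. This neutral arylacetone, a standard ketoreductase substrate, is reduced with the (R)-selective enzyme of step 5 to return at alcohol 17.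

Step 14 (and likewise step 12). The activated β-hydroxy ester may undergo β-elimination to the unsaturated ester faster than the hindered carboxylate displaces the phosphine oxide leaving group. Fallback: acid 15 is esterified under the same Mitsunobu conditions with (S)-pent-4-en-2-ol, a homoallylic alcohol that cannot eliminate in this way, to give (R)-pent-4-en-2-yl 2,4-bis(benzyloxy)-6-[(R)-2-(tert-butyldimethylsilyloxy)propyl]benzoate F6. Lemieux–Johnson cleavage of the terminal alkene (OsO4 cat., NaIO4, 2,6-lutidine) gives (R)-4-oxobutan-2-yl 2,4-bis(benzyloxy)-6-[(R)-2-(tert-butyldimethylsilyloxy)propyl]benzoate F7, and Pinnick oxidation (NaClO2, NaH2PO4, 2-methyl-2-butene) returns to the route at acid 26.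

Step 16 (and likewise step 18). Activation of the β-aroyloxy acid may lead to α-deprotonation and loss of the aroyloxy group, or to rearrangement of the O-acylisourea to an unreactive N-acylurea. Fallback: the order of bond formation is reversed so that no β-acyloxy acid is activated. Alcohol 17 is heated with 2,2,6-trimethyl-4H-1,3-dioxin-4-one in toluene to give (R)-1-[3,5-bis(benzyloxy)phenyl]propan-2-yl 3-oxobutanoate F8. Noyori hydrogenation with RuCl2[(S)-BINAP] and H2 gives (R)-1-[3,5-bis(benzyloxy)phenyl]propan-2-yl (S)-3-hydroxybutanoate F9. Mitsunobu esterification of F9 with acid 15, with inversion, returns to the route at silyl ether 27.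

**Further compounds**

F1 | step 3 | benzyl 2,4-bis(benzyloxy)-6-(2-oxopropyl)benzoate | CC(=O)Cc1cc(OCc2ccccc2)cc(OCc2ccccc2)c1C(=O)OCc1ccccc1
F2 | step 1 | 3,5-bis(benzyloxy)phenyl isopropylcarbamate | CC(C)NC(=O)Oc1cc(OCc2ccccc2)cc(OCc2ccccc2)c1
F3 | step 1 | 3,5-bis(benzyloxy)-2-(trimethylsilyl)phenyl isopropylcarbamate | CC(C)NC(=O)Oc1cc(OCc2ccccc2)cc(OCc2ccccc2)c1[Si](C)(C)C
F0 | step 5 | none | none
F4 | step 7 | 3,5-bis(benzyloxy)phenyl 4-methylbenzenesulfonate | Cc1ccc(cc1)S(=O)(=O)Oc1cc(OCc2ccccc2)cc(OCc2ccccc2)c1
F5 | step 7 | 1-[3,5-bis(benzyloxy)phenyl]propan-2-one | CC(=O)Cc1cc(OCc2ccccc2)cc(OCc2ccccc2)c1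
F6 | step 14 | (R)-pent-4-en-2-yl 2,4-bis(benzyloxy)-6-[(R)-2-(tert-butyldimethylsilyloxy)propyl]benzoate | CC(C)(C)[Si](C)(C)O[C@H](C)Cc1cc(OCc2ccccc2)cc(OCc2ccccc2)c1C(=O)O[C@H](C)CC=C
F7 | step 14 | (R)-4-oxobutan-2-yl 2,4-bis(benzyloxy)-6-[(R)-2-(tert-butyldimethylsilyloxy)propyl]benzoate | CC(C)(C)[Si](C)(C)O[C@H](C)Cc1cc(OCc2ccccc2)cc(OCc2ccccc2)c1C(=O)O[C@H](C)CC=O
F8 | step 16 | (R)-1-[3,5-bis(benzyloxy)phenyl]propan-2-yl 3-oxobutanoate | CC(=O)CC(=O)O[C@H](C)Cc1cc(OCc2ccccc2)cc(OCc2ccccc2)c1
F9 | step 16 | (R)-1-[3,5-bis(benzyloxy)phenyl]propan-2-yl (S)-3-hydroxybutanoate | O[C@@H](C)CC(=O)O[C@H](C)Cc1cc(OCc2ccccc2)cc(OCc2ccccc2)c1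
A1 | alternative 1 | hansforester A tetrabenzyl ether (rings C and E benzylated, ring A free) | Cc1cc(O)cc(O)c1C(=O)O[C@H](C)CC(=O)O[C@H](C)Cc1cc(OCc2ccccc2)cc(OCc2ccccc2)c1C(=O)O[C@H](C)CC(=O)O[C@H](C)Cc1cc(OCc2ccccc2)cc(OCc2ccccc2)c1
A2 | alternative 1 | 6-(2,4-dioxopentyl)-2,2-dimethyl-4H-1,3-dioxin-4-one | CC(=O)CC(=O)CC1=CC(=O)OC(C)(C)O1
A3 | alternative 1 | (R)-1-[3,5-bis(benzyloxy)phenyl]propan-2-yl (R)-3-({2,4-bis(benzyloxy)-6-[(R)-2-{[(R)-3-hydroxybutanoyl]oxy}propyl]benzoyl}oxy)butanoate | O[C@H](C)CC(=O)O[C@H](C)Cc1cc(OCc2ccccc2)cc(OCc2ccccc2)c1C(=O)O[C@H](C)CC(=O)O[C@H](C)Cc1cc(OCc2ccccc2)cc(OCc2ccccc2)c1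
A4 | alternative 2 | hansforester A tetrabenzyl ether (rings A and E benzylated, ring C free) | Cc1cc(OCc2ccccc2)cc(OCc2ccccc2)c1C(=O)O[C@H](C)CC(=O)O[C@H](C)Cc1cc(O)cc(O)c1C(=O)O[C@H](C)CC(=O)O[C@H](C)Cc1cc(OCc2ccccc2)cc(OCc2ccccc2)c1
A5 | alternative 2 | (R)-1-[3,5-bis(benzyloxy)phenyl]propan-2-yl (R)-3-{[(R)-5-{[(R)-3-{[2,4-bis(benzyloxy)-6-methylbenzoyl]oxy}butanoyl]oxy}hex-2-ynoyl]oxy}butanoate | Cc1cc(OCc2ccccc2)cc(OCc2ccccc2)c1C(=O)O[C@H](C)CC(=O)O[C@H](C)CC#CC(=O)O[C@H](C)CC(=O)O[C@H](C)Cc1cc(OCc2ccccc2)cc(OCc2ccccc2)c1
A6 | alternative 2 | 1-methoxy-1,3-bis(trimethylsilyloxy)buta-1,3-diene | COC(O[Si](C)(C)C)=CC(=C)O[Si](C)(C)C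
A7 | alternative 3 | (R)-1-[3,5-bis(benzyloxy)phenyl]propan-2-yl (R)-3-hydroxybutanoate | O[C@H](C)CC(=O)O[C@H](C)Cc1cc(OCc2ccccc2)cc(OCc2ccccc2)c1
A8 | alternative 3 | (R)-propylene oxide | C[C@@H]1CO1
A9 | alternative 3 | carbon monoxide | [C-]#[O+]
A10 | alternative 3 | dicobalt octacarbonyl, Co2(CO)8 | [Co].[Co].[C-]#[O+].[C-]#[O+].[C-]#[O+].[C-]#[O+].[C-]#[O+].[C-]#[O+].[C-]#[O+].[C-]#[O+]
A11 | alternative 3 | 3-hydroxypyridine | Oc1cccnc1
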